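**The pitfall.** A catalyst loading is easily read as working catalyst, but impurity may claim part of it first. The flask stands beside two earlier runs that differ in impurity and in nothing else.

in all of them: substrate 0.069 M; free catalyst 1 mol%
- grey: coupling partner 1.2 equiv; impurity 0.080 mM; run made earlier
- green: coupling partner 1.2 equiv; impurity 0.18 mM; run made earlier
- flask: coupling partner 1.20 equiv; impurity 0.12 mM

- grey (time / min: target / %, substrate / %): 0.200: 3.7, 96.7; 0.333: 5.2, 94.5; 0.667: 10.8, 89.6; 1.33: 19.7, 79.2; 2.50: 35.1, 64.9
- green (time / min: target / %, substrate / %): 0.200: 2.6, 96.9; 0.333: 4.3, 95.3; 0.667: 8.4, 90.8; 1.33: 17.0, 82.7; 2.50: 29.8, 69.2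

(each reading ± 0.3 percentage points)

- apparent order in coupling partner when 20% of the substrate are converted (percent change of the rate of making target for one percent more coupling partner charged)
- apparent order in free catalyst when 20% of the substrate are converted (percent change of the rate of making target for one percent more free catalyst charged)

- no earlier run changes the charge of free catalyst; that part of a forecast is a guess
- no earlier run changes the charge of coupling partner; that part of a forecast is a guess

**Dead share.** Let c be the catalyst charged and y the impurity charged. We suppose that one impurity kills one catalyst. For the flask c is 0.690 mM, so the dead share d = y/c, the fraction of the charge lost to impurity, is 17.4%.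

**Fastest rung.** The readings suggest that this loss comes early. Target in green over target in grey reads 0.827 at 0.333 min and 0.849 at 2.50 min. The ratio of c − y in the two runs is 0.836.

**Middle rung.** In the grey run, the readings at 2.50 min, with c − y taken as working catalyst, give one catalyst round in about 3.78 s on average.

**Slowest rung.** Grey substrate needs minutes, with 79.2% left at 1.33 min, so a round is far shorter than that span. We therefore freeze d. With rate proportional to c − y, our order in catalyst charge for the flask is 1/(1 − d) = 1.21. Partner never varied, so we give it no number.

**The forecast.** It gives 1.2 for catalyst (0.85 to 1.45), beside our 1.21. For partner it gives 0.5 (0 to 1.2), noting that “the split is not identified”.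

**The flask.** The flask gives 1.2 in catalyst and 0.33 in partner.

    free catalyst + impurity → spent catalyst (k = 5190 L mol⁻¹ s⁻¹)
    coupling partner + free catalyst ⇌ catalyst intermediate A (K = 169 L mol⁻¹, k = 17.2 L mol⁻¹ s⁻¹)
    catalyst intermediate B ⇌ free catalyst + target (K = 2.26 M, k = 1.26 s⁻¹)
    substrate + catalyst intermediate A ⇌ catalyst intermediate B (K = 21.0 L mol⁻¹, k = 14.0 L mol⁻¹ s⁻¹)

With impurity as charged, free catalyst turns into spent catalyst at 37 min⁻¹ per free catalyst, a half-life of 1.11 s by that step alone, which is far shorter than the 0.200 min of the first state we hold. In the flask, spent catalyst stands at 17.4% of the catalyst charged after 0.200 min and at 17.4% after 20.0 min, against a dead share of 17.4%.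

(Readings and results are simulated on assumed constants; the scatter is artificial.)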